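The benzene ring is traced back to a symmetric saturated ring, 5-heptadecylcyclohexane-1,3-dione, because ring carbons C1 and C5 carry meta oxygens and C3 carries the heptadecyl chain. The key step makes this six-membered ring in one pot from the acyclic enone (E)-henicos-3-en-2-one and dimethyl malonate: conjugate addition forms C3–C4, Claisen closure through the methyl ketone forms C5–C6, and the surplus ester leaves as CO2. The C4 oxygen is then introduced by enolate hydroxylation of the benzyl vinylogous ester; oxidation to the 1,2-dione aromatises the ring, so the C4 and C5 hydroxyls can be methylated while C1 stays benzylated until the final hydrogenolysis.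

Key step: step 2

Remark: the labels C1–C6 refer to the benzene ring of the target (C1 OH, C3 heptadecyl, C4 and C5 OMe). The stereocentres of 5–7 and 9–11 vanish on aromatisation, so these compounds are carried as racemates or diastereomer mixtures; the target is achiral.

Step 1
Reactants: 1 octadecanal; 2 1-(triphenylphosphoranylidene)propan-2-one
Product: 3 (E)-henicos-3-en-2-one
Conditions: toluene, 90 °C
Reagents that add atoms: none
Why: Wittig olefination of an unhindered aliphatic aldehyde with a ketone-stabilised ylide should give the conjugated enone with the E double bond, as is usual for stabilised ylides.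

Step 2
Reactants: 3 (E)-henicos-3-en-2-one; 4 dimethyl malonate
Product: 8 5-heptadecylcyclohexane-1,3-dione, via dimethyl 2-(2-oxohenicosan-4-yl)malonate 5 (not isolated), via methyl 2-heptadecyl-4,6-dioxocyclohexane-1-carboxylate 6 (not isolated), via 2-heptadecyl-4,6-dioxocyclohexane-1-carboxylic acid 7 (not isolated)
Conditions: NaOMe (1.1 equiv), MeOH/THF, 65 °C; then aq NaOH, 65 °C; then aq HCl to pH 1–2, 70 °C
Reagents that add atoms: none
Why: Methoxide generates the malonate anion, which adds 1,4 to the β-carbon of enone 3 (Michael addition) to give keto diester 5; proton transfer then forms the methyl-side ketone enolate, which attacks one ester carbonyl and expels methoxide (intramolecular Claisen condensation) to give 6, held as its stabilised β-diketone enolate. The closest known reaction type is the malonate Michael–Claisen annulation of β-alkyl methyl enones to 5-alkylcyclohexane-1,3-diones, followed by saponification and thermal decarboxylation of the β-keto acid 7. The single ring closes in a 6-(enolendo)-exo-trig mode, the enolate carbon attacking an ester carbonyl whose C=O lies outside the new ring. No stereocentre survives, because the chain-bearing carbon is stereogenic in 5–7 but lies on the mirror plane of 8. The step needs 1,4- over 1,2-addition, which the soft, reversibly adding malonate anion secures, and closure through the methyl group instead of the internal methylene, which is secured by ring size (six-membered against four-membered) and by the irreversible deprotonation of the cyclic 1,3-dione.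

Step 3
Reactants: 8 5-heptadecylcyclohexane-1,3-dione
Product: 9 3-(benzyloxy)-5-heptadecylcyclohex-2-en-1-one (racemic)
Conditions: BnOH (1.2 equiv), p-TsOH·H2O (cat.), toluene, reflux, Dean–Stark
Reagents that add atoms: benzyl alcohol, OCc1ccccc1
Why: Acid-catalysed condensation of a cyclic 1,3-dione with an alcohol under azeotropic removal of water gives the vinylogous ester, and because the two carbonyls of 8 are mirror-related only one constitutional isomer can form.

Step 4
Reactants: 9 3-(benzyloxy)-5-heptadecylcyclohex-2-en-1-one
Product: 10 3-(benzyloxy)-5-heptadecyl-6-hydroxycyclohex-2-en-1-one (racemic, configuration at C6 not controlled)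
Conditions: LiN(iPr)2 (LDA, 1.2 equiv), THF, −78 °C; then (±)-trans-2-(phenylsulfonyl)-3-phenyloxaziridine (1.3 equiv), −78 °C; AcOH quench at −78 °C
Reagents that add atoms: 2-(phenylsulfonyl)-3-phenyloxaziridine, O=S(=O)(N1OC1c1ccccc1)c1ccccc1
Why: Kinetic deprotonation of a 3-alkoxycyclohexenone by a lithium amide occurs at the α′ carbon C6 next to the chain-bearing C5 (cross-conjugated enolate, as in Stork–Danheiser alkylation), and the N-sulfonyloxaziridine transfers oxygen to that carbon (Davis enolate hydroxylation), probably anti to the chain, although the new stereocentre is irrelevant because it is flattened in step 5.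

Step 5
Reactants: 10 3-(benzyloxy)-5-heptadecyl-6-hydroxycyclohex-2-en-1-one
Product: 12 5-(benzyloxy)-3-heptadecylbenzene-1,2-diol, via 4-(benzyloxy)-6-heptadecylcyclohex-3-ene-1,2-dione 11 (not isolated)
Conditions: (COCl)2 (1.2 equiv), DMSO, CH2Cl2, −78 °C; Et3N, −78 to 0 °C; degassed aqueous work-up under argon
Reagents that add atoms: none
Why: Swern oxidation turns the secondary α-hydroxy ketone into the 1,2-dione 11, which the amine base should enolise twice (at the chain-bearing CH and, vinylogously, at the ring CH2) to the catechol, a tautomerisation driven by aromatic stabilisation, while activated DMSO does not oxidise a catechol on to a quinone.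

Step 6
Reactants: 12 5-(benzyloxy)-3-heptadecylbenzene-1,2-diol
Product: 13 5-(benzyloxy)-1-heptadecyl-2,3-dimethoxybenzene
Conditions: MeI (4 equiv), K2CO3 (4 equiv), acetone, 56 °C, argon
Reagents that add atoms: iodomethane, CI
Why: Williamson ether synthesis, in which both phenoxides are methylated by SN2 attack on iodomethane while the third oxygen stays masked as its benzyl ether.

Step 7
Reactants: 13 5-(benzyloxy)-1-heptadecyl-2,3-dimethoxybenzene
Product: 14 3-heptadecyl-4,5-dimethoxyphenol
Conditions: H2 (1 atm), 10% Pd/C, EtOAc/EtOH, 23 °C
Reagents that add atoms: none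
Why: Catalytic hydrogenolysis cleaves the benzylic C–O bond of the aryl benzyl ether and leaves the aryl methyl ethers, the arene and the alkyl chain untouched.

Compound list
1 | octadecanal | CCCCCCCCCCCCCCCCCC=O | starting material
2 | 1-(triphenylphosphoranylidene)propan-2-one | CC(=O)C=P(c1ccccc1)(c1ccccc1)c1ccccc1 | starting material
3 | (E)-henicos-3-en-2-one | CCCCCCCCCCCCCCCCC/C=C/C(C)=O | intermediate
4 | dimethyl malonate | COC(=O)CC(=O)OC | starting material
5 | dimethyl 2-(2-oxohenicosan-4-yl)malonate (racemic) | CCCCCCCCCCCCCCCCCC(CC(C)=O)C(C(=O)OC)C(=O)OC | intermediate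
6 | methyl 2-heptadecyl-4,6-dioxocyclohexane-1-carboxylate (racemic, diastereomer mixture, present as its sodium enolate) | CCCCCCCCCCCCCCCCCC1CC(=O)CC(=O)C1C(=O)OC | intermediate
7 | 2-heptadecyl-4,6-dioxocyclohexane-1-carboxylic acid (racemic, diastereomer mixture) | CCCCCCCCCCCCCCCCCC1CC(=O)CC(=O)C1C(=O)O | intermediate
8 | 5-heptadecylcyclohexane-1,3-dione (achiral) | CCCCCCCCCCCCCCCCCC1CC(=O)CC(=O)C1 | intermediate
9 | 3-(benzyloxy)-5-heptadecylcyclohex-2-en-1-one (racemic) | CCCCCCCCCCCCCCCCCC1CC(=O)C=C(OCc2ccccc2)C1 | intermediate
10 | 3-(benzyloxy)-5-heptadecyl-6-hydroxycyclohex-2-en-1-one (racemic, C5/C6 relative configuration not defined) | CCCCCCCCCCCCCCCCCC1CC(OCc2ccccc2)=CC(=O)C1O | intermediate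
11 | 4-(benzyloxy)-6-heptadecylcyclohex-3-ene-1,2-dione (racemic) | CCCCCCCCCCCCCCCCCC1CC(OCc2ccccc2)=CC(=O)C1=O | intermediate
12 | 5-(benzyloxy)-3-heptadecylbenzene-1,2-diol | CCCCCCCCCCCCCCCCCc1cc(OCc2ccccc2)cc(O)c1O | intermediate
13 | 5-(benzyloxy)-1-heptadecyl-2,3-dimethoxybenzene | CCCCCCCCCCCCCCCCCc1cc(OCc2ccccc2)cc(OC)c1OC | intermediate
14 | 3-heptadecyl-4,5-dimethoxyphenol | CCCCCCCCCCCCCCCCCc1cc(O)cc(OC)c1OC | target

Total step count: 7
Longest linear sequence: 7 steps (1 → 3 → 8 → 9 → 10 → 12 → 13 → 14)

Steps most likely to fail

Step 4. The lithium enolate may add to the sulfonimine that the oxaziridine releases (imino-aldol consumption of the enolate), and proton exchange between enolate and product may erode the α′ regiocontrol or lead to over-oxidation. Fallback (Rubottom oxidation in place of direct enolate oxidation): setting out from 9, the kinetic enolate would be silylated (LiN(iPr)2, Me3SiCl, THF, −78 °C) to the dienol silyl ether {[5-(benzyloxy)-3-heptadecylcyclohexa-1,5-dien-1-yl]oxy}trimethylsilane F1. Epoxidation at its nucleophilic terminus (mCPBA, NaHCO3, CH2Cl2, 0 °C) and silyl migration should give 3-(benzyloxy)-5-heptadecyl-6-[(trimethylsilyl)oxy]cyclohex-2-en-1-one F2. Et3N·3HF in THF would then free the alcohol, and the route is rejoined at 10.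

Step 5. Surplus activated DMSO may thiomethylate the freshly formed, electron-rich catechol (Pummerer-type ortho-alkylation or methylthiomethyl ether formation), and the catechol may oxidise in air during work-up. Fallback (deliberate over-oxidation, then reductive methylation): setting out from 10, oxidation with 2-iodoxybenzoic acid (IBX, 3 equiv, DMSO, 23 °C) would be pushed past the catechol to the ortho-quinone 5-(benzyloxy)-3-heptadecylcyclohexa-3,5-diene-1,2-dione F3, which is not air-sensitive. Reductive methylation in one flask (Na2S2O4, Me2SO4, KOH, Bu4NBr, THF/H2O, argon) would reduce it and methylate both oxygens. The route is rejoined at 13, so the isolation of 12 and step 6 are also bypassed.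

Step 2. Under methoxide the enolisable enone may be deprotonated and self-condense, the conjugate addition may revert before ring closure, and the long-chain substrate may separate from methanol. Fallback (donor and acceptor roles exchanged): setting out from 1, Wittig reaction with methyl (triphenylphosphoranylidene)acetate (toluene, 90 °C) would give methyl (E)-icos-2-enoate F4. Methyl acetoacetate and NaOMe in MeOH at reflux should add to it to give dimethyl 2-acetyl-3-heptadecylpentanedioate F5, whose acetyl methyl closes onto the remote ester to the same keto ester 6. The same NaOH then HCl treatment would lead through 7 to 8, where the route is rejoined.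

Further compounds
F1 | step 4 | {[5-(benzyloxy)-3-heptadecylcyclohexa-1,5-dien-1-yl]oxy}trimethylsilane (racemic) | CCCCCCCCCCCCCCCCCC1CC(OCc2ccccc2)=CC(O[Si](C)(C)C)=C1
F2 | step 4 | 3-(benzyloxy)-5-heptadecyl-6-[(trimethylsilyl)oxy]cyclohex-2-en-1-one (racemic) | CCCCCCCCCCCCCCCCCC1CC(OCc2ccccc2)=CC(=O)C1O[Si](C)(C)C
F3 | step 5 | 5-(benzyloxy)-3-heptadecylcyclohexa-3,5-diene-1,2-dione | CCCCCCCCCCCCCCCCCC1=CC(OCc2ccccc2)=CC(=O)C1=O
F4 | step 2 | methyl (E)-icos-2-enoate | CCCCCCCCCCCCCCCCC/C=C/C(=O)OC
F5 | step 2 | dimethyl 2-acetyl-3-heptadecylpentanedioate (racemic, diastereomer mixture) | CCCCCCCCCCCCCCCCCC(CC(=O)OC)C(C(C)=O)C(=O)OC
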